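The numbers in the tables are calculated from invented constants, noise included.

At the 1.5 h reading, watch two figures, target and over-reaction product, both in percent of the starting material charged.

| flask | starting material | coupling partner | second substrate | protic impurity | temperature | remark | time |
|---|---|---|---|---|---|---|---|
| Tuesday's | 0.30 M | 0.30 M | 0.15 M | 0.060 M | 20 °C | run made earlier |  |
| Monday's | 0.30 M | 0.30 M | 0.075 M | 0.060 M | 31 °C | run made earlier |  |
| Wednesday's | 0.30 M | 0.30 M | 0.11 M | 0.060 M | 20 °C | run made earlier |  |
| Saturday's | 0.30 M | 0.15 M | 0.15 M | 0.060 M | 31 °C | run made earlier |  |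
| dawn | 0.30 M (fed, over 50 min) | 0.300 M | 0.150 M | 0.0600 M |  | the addition at −15 °C, then warmed to 25 °C; the feed brings no volume worth counting | 1.5 h |
| summer | 0.30 M (fed, over 50 min) | 0.300 M | 0.150 M | 0.0600 M | 25 °C | all else is in the flask from the start; the feed brings no volume worth counting | 1.5 h |
| winter | 0.30 M | 0.300 M | 0.150 M | 0.0600 M | 25 °C | everything together at the start | 1.5 h |
| midnight | 0.30 M | 0.300 M | 0.150 M (fed, over 50 min) | 0.0600 M | 25 °C | all else is in the flask from the start; the feed brings no volume worth counting | 1.5 h |

| run | time / min | target / % | over-reaction product / % |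
|---|---|---|---|
| Tuesday's | 6.00 | 7 | 0 |
| Tuesday's | 20.0 | 15 | 1 |
| Tuesday's | 30.0 | 17 | 5 |
| Tuesday's | 50.0 | 12 | 7 |
| Tuesday's | 60.0 | 13 | 9 |
| Tuesday's | 90.0 | 12 | 8 |
| Monday's | 8.00 | 13 | 5 |
| Monday's | 20.0 | 11 | 10 |
| Monday's | 40.0 | 9 | 10 |
| Monday's | 60.0 | 9 | 16 |
| Monday's | 80.0 | 8 | 19 |
| Monday's | 120 | 4 | 21 |
| Wednesday's | 20.0 | 14 | 2 |
| Wednesday's | 40.0 | 17 | 7 |
| Wednesday's | 50.0 | 17 | 6 |
| Wednesday's | 80.0 | 12 | 11 |
| Wednesday's | 90.0 | 14 | 14 |
| Wednesday's | 120 | 12 | 12 |
| Saturday's | 8.00 | 8 | 3 |
| Saturday's | 15.0 | 7 | 0 |
| Saturday's | 30.0 | 4 | 1 |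
| Saturday's | 60.0 | 3 | 1 |
| Saturday's | 120 | 0 | 1 |

(standard deviation of a reading: 1.5 percentage points)

- a reading or a percentage of target counts all its forms, free or not

- the flask that comes out highest in share of target in target plus over-reaction product, or "all alike" when all lie within 1.5 percentage points (dawn / summer / winter / midnight / all alike)
- share of target in target plus over-reaction product at the end, dawn
- share of target in target plus over-reaction product at the end, summer
- share of target in target plus over-reaction product at the end, winter
- share of target in target plus over-reaction product at the end, midnight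

Two chemists dispute the feed. The first holds the even view: each channel is first order in starting material, so the order of charging moves little. The end shares read from Tuesday's run, 60.0 %, and Wednesday's, 50.0 %, then put summer and winter together near those readings.

The second follows one molecule of coupling partner and asks whom it meets. A second substrate or a protic impurity takes one partner, a target costs one, and an over-reaction product costs 2. Hence the partner budget: the coupling partner left per starting material charged once second substrate and protic impurity have taken their full charges, here 30.0 %. By that count coupling partner is the limiting reagent towards starting material. Its counterpart in the readings is the spend: target plus 2 times over-reaction product.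

Tuesday's budget is the same, and its spend reads 28.0 % at 90.0 min. Wednesday's budget is 43.3 %, and its spend reads 42.0 % at 90.0 min and 36.0 % at 120 min. Saturday's budget is −20.0 %, and its target reads 0 % at 120 min. Within Tuesday's run the share reads 93.8 % at a spend of 17.0 % at 20.0 min, and 60.0 % at a spend of 28.0 % at 90.0 min.

So the second chemist expects order to matter. In summer the starting material comes in over 50 min while second substrate and protic impurity stand in the flask from the start, so the spend should stay under budget. In winter the customers compete from the start, so the spend should land near it. In midnight second substrate arrives late, so the spend should overrun. My reckoning follows this view: summer clearly above winter, and midnight lowest. Dawn is fed like summer, but its addition runs colder than any earlier run, so its place stays open. The forecast takes the even side on summer against winter, with dawn highest at 58 %, summer 50 %, winter 50 % and midnight 30 %, holding that “a slow feed changes little”.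

The flasks give 61.3 % in dawn, 55.5 % in summer, 41.4 % in winter and 29.8 % in midnight, so dawn stands highest.

    starting material + coupling partner ⇌ target (K = 0.930 L mol⁻¹, k = 0.00190 L mol⁻¹ s⁻¹, Ea = 70.0 kJ mol⁻¹, ΔH = −81.0 kJ mol⁻¹)
    second substrate + coupling partner ⇌ second product (K = 120 L mol⁻¹, k = 0.00510 L mol⁻¹ s⁻¹, Ea = 58.0 kJ mol⁻¹, ΔH = −79.0 kJ mol⁻¹)
    coupling partner + protic impurity → quenched reagent (k = 0.0130 L mol⁻¹ s⁻¹, Ea = 68.0 kJ mol⁻¹)
    coupling partner + target → over-reaction product (k = 0.00700 L mol⁻¹ s⁻¹, Ea = 71.0 kJ mol⁻¹)
    starting material + target ⇌ idle adduct, settled at all times (K = 7.60 L mol⁻¹, ΔH = 27.0 kJ mol⁻¹)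
    (constants at 25 °C)

Against the budget of 30.0 %, the spend is 22.9 % in summer, 28.6 % in winter and 37.9 % in midnight. The even view has its region at 15.0 h, where summer's share is 11.9 % and winter's 11.0 %. A flask like midnight with 1.2 M of coupling partner has a budget of 330 %, above the 200 % that full over-reaction costs. It ends with over-reaction product at 95.9 % and a share of 0.681 %.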